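**Two exits.** Follow one molecule. A single-handed free catalyst meets a racemate while solid reagent slowly feeds partner, and each molecule of product leaves the round by a left or a right exit.

all flasks: left-handed substrate 0.020 M; right-handed substrate 0.020 M
- Wednesday's: solid reagent 0.022 M; free catalyst 1 mM; the very flask that is asked about, followed so far
- Thursday's: solid reagent 0.022 M; free catalyst 0.67 mM; run made earlier
- flask: solid reagent 0.0220 M; free catalyst 1.0 mM; time 10 min

| run | time / min | left-handed product / % | right-handed product / % |
|---|---|---|---|
| Wednesday's | 1.33 | 0.4 | 0 |
| Wednesday's | 2.50 | 1.0 | 0.9 |
| Wednesday's | 4.00 | 2.1 | 1.4 |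
| Wednesday's | 5.00 | 3.5 | 2.0 |
| Thursday's | 0.833 | 0.2 | 0.2 |
| Thursday's | 2.50 | 1.1 | 0.1 |
| Thursday's | 5.00 | 1.7 | 0.9 |
| Thursday's | 8.00 | 4.0 | 2.7 |

(readings scatter by 0.5 percentage points)

- excess of left-handed product over right-handed product in the product at 30 s
- excess of left-handed product over right-handed product in the product at 10 min
- part of the left-handed substrate and right-handed substrate charged together that has reacted at 10 min

- free catalyst is single-handed; left-handed substrate and right-handed substrate are mirror images of each other, charged as a racemate, each of them at the stated concentration
- solid reagent is a solid; its amount is given per volume of the solution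
- candidate steps: free catalyst + left-handed substrate <-> catalyst intermediate A; free catalyst + right-handed substrate <-> catalyst intermediate B; partner + catalyst intermediate A -> free catalyst + left-handed product; partner + catalyst intermediate B -> free catalyst + right-handed product; partner -> decomposition product; solid reagent <-> partner; partner + free catalyst -> spent catalyst
- at the start none of the solid reagent is in solution
- an excess is the difference of the two amounts in percent of their sum
- an excess is below zero if the other one leads

**First estimate.** The two runs pooled put 63.1% of the product on the left. I call this the left chance: the chance that a finished molecule of product is left-handed. Left chance less right chance is the excess, so I expect 26.1% at 30 s. The odds, 1.71, are a selectivity factor.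

**First doubt.** Thursday's run had less catalyst, so perhaps the chance moves with the charge. It doesn't show: Wednesday's readings alone give 61.9%, Thursday's 64.2%, and a scatter of 0.5 percentage points can't part those.

**The forecast.** It says 25%, 22% and 18%, with the warning “Selectivity may shift as partner builds”. I take over its conversion.

**Second doubt.** The left exit draws on its own substrate harder, so the odds must sag. At 18% reacted, left-handed substrate stands to right-handed substrate at 0.892. I charge the run half of that loss, which brings my excess at 10 min down to 23.5%.

**The flask.** It gives 27.4%, 25.8% and 14.3%.

    free catalyst + left-handed substrate ⇌ catalyst intermediate A (K = 70.0 M⁻¹, k = 160 M⁻¹ s⁻¹)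
    free catalyst + right-handed substrate ⇌ catalyst intermediate B (K = 110 M⁻¹, k = 41.0 M⁻¹ s⁻¹)
    partner + catalyst intermediate A → free catalyst + left-handed product (k = 6.50 M⁻¹ s⁻¹)
    partner + catalyst intermediate B → free catalyst + right-handed product (k = 2.40 M⁻¹ s⁻¹)
    partner → decomposition product (k = 2.20 × 10⁻⁶ s⁻¹)
    solid reagent ⇌ partner, rate k6*(cs6 - [partner]) while solid is left; crystals form when [partner] > cs6 (solubility = 9.10 mM, k = 0.00230 s⁻¹)
    partner + free catalyst → spent catalyst (k = 0.0170 M⁻¹ s⁻¹)

**Why so.** Carried to 14.3% reacted, the left chance gives 24.2% here. For the neighbour with 0.0025 M of free catalyst and 24.3% reacted, it gives 22.4%, against the simulated 25.2%. In this flask left leads, though at 5.00 min catalyst intermediate B holds 47.0% of the catalyst and catalyst intermediate A 29.7%, because catalyst intermediate B falls back to free catalyst and right-handed substrate. With that undoing taken away, the forecast's 22% fails: the excess at 10 min becomes −91.5%.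

All runs are simulated from invented constants, and the scatter is random.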